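The pyrrole ring is cut at N1–C5 and C4–C5, so that C5 with its acetyl group becomes a one-carbon ylide unit and the atoms N1, C2 (ester), C3 and C4 (both indol-3-yl) become an N-tosyl 1-azadiene. In one operation an acetonyl sulfonium ylide adds to C4, nitrogen closes the five-membered ring with loss of dimethyl sulfide, and elimination of sulfinate aromatises it. The feature exploited is the 2,5-diacylated pyrrole ring: the C5 ketone stabilises the ylide and acidifies H5, while the C2 ester activates the azadiene. The precursor is the N-tosyl imine of methyl 3,4-bis(1-Boc-indol-3-yl)-2-oxobut-3-enoate, assembled by Knoevenagel condensation of two indole building blocks.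

Key step: step 6

Assumption: the C3=C4 double bond of 4, 5 and 7 is drawn E (indolyl groups cis), the isomer expected to dominate; the other isomer should serve equally, because this geometry and the labile imine geometry are both erased in the annulation.

Step 1
Reactants: 1 indole-3-pyruvic acid
Product: 2 methyl 3-(1H-indol-3-yl)-2-oxopropanoate (largely enolised in solution)
Conditions: MeI (1.2 equiv), KHCO3 (1.2 equiv), DMF, rt
Reagents that add atoms: iodomethane, CI
Why: Hydrogencarbonate deprotonates only the carboxylic acid, so SN2 O-alkylation of the carboxylate should give the methyl ester without touching the enol or the indole N–H.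

Step 2
Reactants: 2 methyl 3-(1H-indol-3-yl)-2-oxopropanoate; 3 indole-3-carbaldehyde
Product: 4 methyl (E)-3,4-bis(1H-indol-3-yl)-2-oxobut-3-enoate
Conditions: piperidine (0.3 equiv), AcOH (0.3 equiv), 4 Å MS, MeCN, 70 °C
Reagents that add atoms: none
Why: Knoevenagel condensation in which piperidinium acetate converts 3 into its indoleninium-type iminium ion, the enol-rich keto ester adds through C3, and piperidine is expelled with help from the free indole nitrogen, a Mannich–elimination path that should avoid a persistent γ-hydroxy ester and its lactonisation.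

Step 3
Reactants: 4 methyl (E)-3,4-bis(1H-indol-3-yl)-2-oxobut-3-enoate
Product: 5 methyl (E)-3,4-bis(1-Boc-indol-3-yl)-2-oxobut-3-enoate
Conditions: Boc2O (2.5 equiv), DMAP (0.1 equiv), MeCN, rt
Reagents that add atoms: di-tert-butyl dicarbonate, CC(C)(C)OC(=O)OC(=O)OC(C)(C)C
Why: DMAP-catalysed N-acylation of the two indole N–H groups, the only acidic sites of a non-enolisable enone, and the carbamates also shut off the vinylogous-amide donation into C2 and C4 that would otherwise blunt steps 4 and 6.

Step 4
Reactants: 5 methyl (E)-3,4-bis(1-Boc-indol-3-yl)-2-oxobut-3-enoate; 6 p-toluenesulfonamide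
Product: 7 methyl (E)-3,4-bis(1-Boc-indol-3-yl)-2-(tosylimino)but-3-enoate
Conditions: TsNH2 (1.2 equiv), TiCl4 (0.6 equiv), Et3N (3 equiv), CH2Cl2, 0 °C to rt; filtered through Celite, used without chromatography
Reagents that add atoms: none
Why: TiCl4-mediated dehydrative condensation of a sulfonamide with the activated α-keto ester carbonyl, in which the excess amine buffers the Lewis acid so that the indole carbamates should survive at low temperature.

Step 5
Reactants: 8 chloroacetone
Product: 9 dimethyl(2-oxopropyl)sulfonium chloride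
Conditions: Me2S (1.5 equiv), acetone, rt
Reagents that add atoms: dimethyl sulfide, CSC
Why: SN2 alkylation of the soft sulfide by the activated α-chloro ketone, with the sulfonium salt expected to crystallise from acetone.

Step 6
Reactants: 7 methyl (E)-3,4-bis(1-Boc-indol-3-yl)-2-(tosylimino)but-3-enoate; 9 dimethyl(2-oxopropyl)sulfonium chloride
Product: 13 methyl 5-acetyl-3,4-bis(1-Boc-indol-3-yl)-1H-pyrrole-2-carboxylate, via dimethylsulfonium acetonylide 10 (not isolated), via trans-N-tosyl-2-pyrroline 11 (not isolated), via 3H-pyrrole 12 (not isolated)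
Conditions: 9 (1.3 equiv), Cs2CO3 (3 equiv), 4 Å MS, MeCN, 0 °C to rt, then 50 °C
Reagents that add atoms: none
Why: Cs2CO3 deprotonates 9 to the acetyl-stabilised ylide 10, which adds reversibly to C4 of the azadiene (C4–C5), and the sulfonamide nitrogen of the resulting aza-enolate displaces dimethyl sulfide at C5 (N1–C5) to give pyrroline 11; on warming, the base removes H5 next to the acetyl group, p-toluenesulfinate leaves from N1 to give the 3H-pyrrole 12, and a proton shift from C4 to N1 delivers the aromatic pyrrole. The closest known reaction type is the formal [4+1] annulation of carbonyl-stabilised sulfonium ylides with α,β-unsaturated N-sulfonyl imines, followed by sulfinate elimination. The single ring closes in a 5-exo-tet mode, nitrogen attacking C5 with the breaking C–S bond outside the ring. The transient stereocentres C4 and C5 of 11 (trans expected from the reversible addition) are erased on aromatisation, so no stereocontrol is needed. The step needs 1,4- over 1,2-addition and closure through nitrogen instead of carbon: reversible addition of the stabilised ylide and the slow three-membered closures (aziridine, cyclopropane) should funnel the betaines into the five-membered ring, the Boc groups keep C4 electrophilic, and the acetyl group makes H5 acidic enough for the elimination.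

Step 7
Reactants: 13 methyl 5-acetyl-3,4-bis(1-Boc-indol-3-yl)-1H-pyrrole-2-carboxylate
Product: 14 methyl 5-acetyl-3,4-bis(1H-indol-3-yl)-1H-pyrrole-2-carboxylate
Conditions: diphenyl ether, 180 °C, argon
Reagents that add atoms: none
Why: Thermolysis of indole N-Boc carbamates releases 2-methylpropene and CO2 without acid, base or nucleophile, so the ester, the ketone and the electron-rich free indoles are not exposed to any reagent.

Compound list
1 | indole-3-pyruvic acid | OC(=O)C(=O)Cc1c[nH]c2ccccc12 | starting material
2 | methyl 3-(1H-indol-3-yl)-2-oxopropanoate | COC(=O)C(=O)Cc1c[nH]c2ccccc12 | intermediate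
3 | indole-3-carbaldehyde | O=Cc1c[nH]c2ccccc12 | starting material
4 | methyl (E)-3,4-bis(1H-indol-3-yl)-2-oxobut-3-enoate | COC(=O)C(=O)/C(c1c[nH]c2ccccc12)=C/c1c[nH]c2ccccc12 | intermediate
5 | methyl (E)-3,4-bis[1-(tert-butoxycarbonyl)indol-3-yl]-2-oxobut-3-enoate | COC(=O)C(=O)/C(c1cn(C(=O)OC(C)(C)C)c2ccccc12)=C/c1cn(C(=O)OC(C)(C)C)c2ccccc12 | intermediate
6 | p-toluenesulfonamide | Cc1ccc(S(N)(=O)=O)cc1 | starting material
7 | methyl (E)-3,4-bis[1-(tert-butoxycarbonyl)indol-3-yl]-2-(tosylimino)but-3-enoate (imine geometry labile, not specified) | COC(=O)C(=NS(=O)(=O)c1ccc(C)cc1)/C(c1cn(C(=O)OC(C)(C)C)c2ccccc12)=C/c1cn(C(=O)OC(C)(C)C)c2ccccc12 | intermediate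
8 | chloroacetone | CC(=O)CCl | starting material
9 | dimethyl(2-oxopropyl)sulfonium chloride | CC(=O)C[S+](C)C.[Cl-] | intermediate
10 | dimethylsulfonium acetonylide | CC(=O)[CH-][S+](C)C | intermediate
11 | methyl 4,5-trans-5-acetyl-3,4-bis[1-(tert-butoxycarbonyl)indol-3-yl]-1-tosyl-4,5-dihydro-1H-pyrrole-2-carboxylate (racemic, one enantiomer drawn) | COC(=O)C1=C(c2cn(C(=O)OC(C)(C)C)c3ccccc23)[C@@H](c2cn(C(=O)OC(C)(C)C)c3ccccc23)[C@H](C(C)=O)N1S(=O)(=O)c1ccc(C)cc1 | intermediate
12 | methyl 2-acetyl-3,4-bis[1-(tert-butoxycarbonyl)indol-3-yl]-3H-pyrrole-5-carboxylate (racemic at C3) | COC(=O)C1=C(c2cn(C(=O)OC(C)(C)C)c3ccccc23)C(c2cn(C(=O)OC(C)(C)C)c3ccccc23)C(C(C)=O)=N1 | intermediate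
13 | methyl 5-acetyl-3,4-bis[1-(tert-butoxycarbonyl)indol-3-yl]-1H-pyrrole-2-carboxylate | COC(=O)c1[nH]c(C(C)=O)c(-c2cn(C(=O)OC(C)(C)C)c3ccccc23)c1-c1cn(C(=O)OC(C)(C)C)c2ccccc12 | intermediate
14 | methyl 5-acetyl-3,4-bis(1H-indol-3-yl)-1H-pyrrole-2-carboxylate | COC(=O)c1[nH]c(C(C)=O)c(-c2c[nH]c3ccccc23)c1-c1c[nH]c2ccccc12 | target

Total step count: 7. Longest linear sequence: 6 steps (1, 2, 3, 4, 6, 7); step 5 is a one-step side branch.

Steps most likely to fail

Step 6. The ylide may add 1,2 at the very electrophilic imino ester carbon and end in aziridination, the betaine may close through carbon to a cyclopropane, or traces of water may hydrolyse the sulfonyl imine before the annulation. The fallback sets out from enone 5 and builds the same ring by an electrocyclisation–dehydrogenation sequence. Condensation of 5 with aminoacetone hydrochloride (pyridine, 4 Å MS, 60 °C) should give the 2-aza-diene methyl (E)-3,4-bis(1-Boc-indol-3-yl)-2-[(2-oxopropyl)imino]but-3-enoate F1. Its 2-azapentadienyl anion should cyclise in the same flask by 1,5-electrocyclisation, as known for enones with α-amino nitriles and esters, to methyl 2-acetyl-3,4-bis(1-Boc-indol-3-yl)-3,4-dihydro-2H-pyrrole-5-carboxylate F2. Dehydrogenation with DDQ in toluene at rt comes back to the route at 13.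

Step 2. The keto ester may self-condense faster than it reacts with the weakly electrophilic aldehyde, an aldol intermediate may lactonise to a furanone instead of dehydrating, or a second nucleophile may add to the alkylidene-indolenine stage. The fallback sets out from 2 and forms the C4–indole bond instead of the C3=C4 bond. Aminomethylenation with tert-butoxybis(dimethylamino)methane (THF, 50 °C) should give the enaminone methyl 4-(dimethylamino)-3-(1H-indol-3-yl)-2-oxobut-3-enoate F3. Acid-promoted addition–elimination of indole (1 equiv, AcOH, rt to 40 °C) at the enaminone β-carbon, with loss of dimethylamine, comes back to the route at 4.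

Step 4. The Lewis acid may strip the Boc groups, condensation at the hindered ketone may stall, or the imine may hydrolyse during isolation. The fallback sets out from 5 and avoids Lewis acid and water release. Oximation (NH2OH·HCl, NaOAc, MeOH, rt) should give methyl (E)-3,4-bis(1-Boc-indol-3-yl)-2-(hydroxyimino)but-3-enoate F4. Treatment with p-toluenesulfinyl chloride and Et3N (CH2Cl2, −20 °C to rt) should give the O-sulfinyl oxime methyl (E)-3,4-bis(1-Boc-indol-3-yl)-2-[(p-tolylsulfinyl)oxyimino]but-3-enoate F5. This should rearrange on warming by N–O homolysis and recombination, the known route from unsaturated ketoximes to N-sulfonyl 1-azadienes, and comes back to the route at 7.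

Further compounds
F1 | step 6 | methyl (E)-3,4-bis[1-(tert-butoxycarbonyl)indol-3-yl]-2-[(2-oxopropyl)imino]but-3-enoate | COC(=O)C(=NCC(C)=O)/C(c1cn(C(=O)OC(C)(C)C)c2ccccc12)=C/c1cn(C(=O)OC(C)(C)C)c2ccccc12
F2 | step 6 | methyl 2-acetyl-3,4-bis[1-(tert-butoxycarbonyl)indol-3-yl]-3,4-dihydro-2H-pyrrole-5-carboxylate (mixture of diastereomers) | COC(=O)C1=NC(C(C)=O)C(c2cn(C(=O)OC(C)(C)C)c3ccccc23)C1c1cn(C(=O)OC(C)(C)C)c2ccccc12
F3 | step 2 | methyl 4-(dimethylamino)-3-(1H-indol-3-yl)-2-oxobut-3-enoate (alkene geometry of no consequence) | COC(=O)C(=O)C(=CN(C)C)c1c[nH]c2ccccc12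
F4 | step 4 | methyl (E)-3,4-bis[1-(tert-butoxycarbonyl)indol-3-yl]-2-(hydroxyimino)but-3-enoate | COC(=O)C(=NO)/C(c1cn(C(=O)OC(C)(C)C)c2ccccc12)=C/c1cn(C(=O)OC(C)(C)C)c2ccccc12
F5 | step 4 | methyl (E)-3,4-bis[1-(tert-butoxycarbonyl)indol-3-yl]-2-[(p-tolylsulfinyl)oxyimino]but-3-enoate | COC(=O)C(=NOS(=O)c1ccc(C)cc1)/C(c1cn(C(=O)OC(C)(C)C)c2ccccc12)=C/c1cn(C(=O)OC(C)(C)C)c2ccccc12
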